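Ring A carries oxygen on C5, C7 and C8a and carbon on C4a, C6 and C8, so it can be read as three carbon-substituted ynol ethers (C4a–C5, C6–C7, C8–C8a) joined head to tail. The route cuts C4a–C8a, C5–C6 and C7–C8. An open-chain diyne, in which an ethoxy ynone and a propynyl ether are linked through C4, C3, the stereodefined C2 and O1, is cyclotrimerised with a silyloxypropyne on cationic rhodium. This closes rings A and B at once and places all six arene substituents. C2 is set by a Noyori hydrogenation and never touched again; two mild deprotections finish the synthesis.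

Key step: step 11

Remark: atoms of open-chain intermediates are named by the chromanone position they become (O1, C2, C3, C4, C4a, C5–C8, C8a); racemic BINAP is assumed to suffice in the key step because no stereogenic element is formed there.

Step 1
Reactants: 1 octadecanoyl chloride (stearoyl chloride); 2 potassium ethyl malonate (KO2CCH2CO2Et)
Product: 4 ethyl 3-oxoicosanoate, via 2-(ethoxycarbonyl)-3-oxoicosanoic acid 3 (not isolated)
Conditions: 2 (2 equiv), MgCl2, Et3N, MeCN, 0 °C → rt; then 1, rt; 1 M HCl
Reagents that add atoms: none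
Why: The magnesium chelate of the malonate half-ester is C-acylated by the acid chloride and the adduct loses CO2 on acidification (Claisen-type acylation with decarboxylation), which adds the two carbons that become C3 and C4.

Step 2
Reactants: 4 ethyl 3-oxoicosanoate
Product: 5 ethyl (S)-3-hydroxyicosanoate
Conditions: RuCl2[(S)-BINAP] (0.5 mol%), H2 (50 bar), EtOH, 50 °C
Reagents that add atoms: none
Why: Noyori asymmetric hydrogenation of a β-keto ester, in which the ester carbonyl chelates ruthenium and the (S)-BINAP ligand directs hydride to the face that gives the (S)-carbinol, the future C2.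

Step 3
Reactants: 5 ethyl (S)-3-hydroxyicosanoate
Product: 6 (S)-icosane-1,3-diol
Conditions: LiAlH4, THF, 0 °C → rt
Reagents that add atoms: none
Why: Hydride reduction of the ester to the primary alcohol, which leaves the carbinol centre and its S configuration untouched.

Step 4
Reactants: 6 (S)-icosane-1,3-diol
Product: 7 (S)-1-[(triisopropylsilyl)oxy]icosan-3-ol
Conditions: i-Pr3SiCl (1.05 equiv), imidazole, CH2Cl2, 0 °C → rt
Reagents that add atoms: triisopropylsilyl chloride, CC(C)[Si](Cl)(C(C)C)C(C)C
Why: Sterically controlled silyl ether formation at the primary hydroxyl; the triisopropylsilyl group is chosen because it should not migrate to the neighbouring secondary alkoxide generated in step 5.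

Step 5
Reactants: 7 (S)-1-[(triisopropylsilyl)oxy]icosan-3-ol; 8 trichloroethylene
Product: 11 triisopropyl{[(3S)-3-(prop-1-yn-1-yloxy)icosyl]oxy}silane, via dichlorovinyl ether 9 (not isolated), via lithium alkoxyacetylide 10 (not isolated)
Conditions: KH, THF, 0 °C; 8, −78 °C → rt; n-BuLi (2.5 equiv), −78 → −40 °C; MeI, DMPU, −78 °C → rt
Reagents that add atoms: iodomethane, CI
Why: The potassium alkoxide adds to dichloroacetylene formed in situ, n-BuLi then effects dehydrochlorination and chlorine–lithium exchange, and C-methylation of the acetylide gives the propynyl ether (ynol ether synthesis through a 1,2-dichlorovinyl ether); the carbinol C–O bond is never broken, so the S configuration is retained.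

Step 6
Reactants: 11 triisopropyl{[(3S)-3-(prop-1-yn-1-yloxy)icosyl]oxy}silane
Product: 12 (S)-3-(prop-1-yn-1-yloxy)icosan-1-ol
Conditions: Bu4NF, THF, 0 °C → rt
Reagents that add atoms: none
Why: Fluoride desilylation of the primary silyl ether under basic, acid-free conditions to which the ynol ether is inert.

Step 7
Reactants: 12 (S)-3-(prop-1-yn-1-yloxy)icosan-1-ol
Product: 13 (S)-3-(prop-1-yn-1-yloxy)icosanal
Conditions: Dess–Martin periodinane, NaHCO3, CH2Cl2, 0 °C
Reagents that add atoms: none
Why: Dess–Martin oxidation under bicarbonate buffer stops at the aldehyde, keeps acid away from the ynol ether and avoids the amine bases that could expel the alkynyloxy group from the β-position.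

Step 8
Reactants: 13 (S)-3-(prop-1-yn-1-yloxy)icosanal; 14 ethoxyacetylene
Product: 16 (5S)-1-ethoxy-5-(prop-1-yn-1-yloxy)docos-1-yn-3-ol (both C3 epimers), via lithium ethoxyacetylide 15 (not isolated)
Conditions: 14, n-BuLi, THF, −78 °C; then 13, −78 °C; H2O quench
Reagents that add atoms: none
Why: 1,2-Addition of a lithium acetylide to the aldehyde at −78 °C should outrun enolisation; the new C3 carbinol forms without selectivity, which does not matter because it is oxidised in step 9, and the basic quench guards the adduct against Meyer–Schuster rearrangement.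

Step 9
Reactants: 16 (5S)-1-ethoxy-5-(prop-1-yn-1-yloxy)docos-1-yn-3-ol
Product: 17 (S)-1-ethoxy-5-(prop-1-yn-1-yloxy)docos-1-yn-3-one
Conditions: MnO2 (activated, excess), CH2Cl2, rt
Reagents that add atoms: none
Why: Heterogeneous MnO2 oxidation of a propargylic alcohol to the conjugated ynone under neutral conditions, which should leave both ynol ethers and the β-alkynyloxy ketone intact.

Step 10
Reactants: 18 propyne
Product: 21 triisopropyl(prop-1-yn-1-yloxy)silane, via 1-propynyllithium 19 (not isolated), via lithium prop-1-yn-1-olate 20 (not isolated)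
Conditions: 18, LiN(SiMe3)2 (2.1 equiv), t-BuOOH, THF, −78 → 0 °C; then i-Pr3SiOTf, −78 → 0 °C
Reagents that add atoms: tert-butyl hydroperoxide, CC(C)(C)OO; triisopropylsilyl trifluoromethanesulfonate, CC(C)[Si](OS(=O)(=O)C(F)(F)F)(C(C)C)C(C)C
Why: Electrophilic oxygenation of the lithium acetylide by lithium tert-butyl peroxide gives the lithium ynolate, which the bulky silyl triflate traps on oxygen (ynolate O-silylation).

Step 11
Reactants: 17 (S)-1-ethoxy-5-(prop-1-yn-1-yloxy)docos-1-yn-3-one; 21 triisopropyl(prop-1-yn-1-yloxy)silane
Product: 22 (S)-5-ethoxy-2-heptadecyl-6,8-dimethyl-7-[(triisopropylsilyl)oxy]chroman-4-one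
Conditions: [Rh(cod)2]BF4 (10 mol%), rac-BINAP (10 mol%), H2 then Ar, CH2Cl2; 21 (3 equiv); 17 added over 4 h, 23 °C
Reagents that add atoms: none
Why: Proposed new method: the cationic monovalent rhodium bisphosphine fragment, freed of cod by the hydrogen pre-treatment, should bind the electron-poor ynone alkyne and the electron-rich propynyl ether of 17, couple them oxidatively at C4a–C8a, then insert 21 and close the arene by reductive elimination, forming C7–C8 and C5–C6. The closest known reaction types are (2+2+2) cycloadditions of tethered diynes with alkynyl ethers on cationic rhodium bisphosphine catalysts and the head-to-tail cyclotrimerisation of alkynyl ethers; new here is the union of three oxygenated alkynes, one a push–pull ynone, into a hexasubstituted ring. Ring B closes in the oxidative coupling, where the four-atom tether C4–C3–C2–O1 enforces a six-membered oxacycle fused to a rhodacyclopentadiene of trivalent rhodium bonded to C5 and C8, and ring A closes in the insertion and reductive elimination sequence. No stereocentre is created, and C2 with its C–O bond is a spectator. The step needs cross-selectivity and one orientation of 21: the tether makes the first coupling intramolecular and slow addition of 17 into excess 21 should suppress diyne self-reaction, while polarity matching should set the orientation, since C8 of the metallacycle is a nucleophilic enol-ether β-carbon that bonds to the oxygen-bearing carbon of 21, and the nucleophilic methyl-bearing carbon of 21 ends on C5, the electrophilic β-carbon of the C4 enone. Room temperature and the absence of acid and base should spare the retro-ene-prone secondary ynol ether and the elimination-prone β-alkynyloxy ketone.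

Step 12
Reactants: 22 (S)-5-ethoxy-2-heptadecyl-6,8-dimethyl-7-[(triisopropylsilyl)oxy]chroman-4-one
Product: 23 (S)-5-ethoxy-2-heptadecyl-7-hydroxy-6,8-dimethylchroman-4-one
Conditions: Bu4NF, AcOH (1:1), THF, 0 °C → rt
Reagents that add atoms: none
Why: Fluoride cleavage of the aryl silyl ether, buffered with acetic acid so that no free phenoxide or enolate can open ring B by retro-oxa-Michael reaction, the only path that could racemise C2.

Step 13
Reactants: 23 (S)-5-ethoxy-2-heptadecyl-7-hydroxy-6,8-dimethylchroman-4-one
Product: 24 (S)-2-heptadecyl-5,7-dihydroxy-6,8-dimethylchroman-4-one (target)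
Conditions: BCl3 (3 equiv), CH2Cl2, −78 → 0 °C; then H2O
Reagents that add atoms: none
Why: BCl3 bridges the C4 carbonyl and the peri C5 ether oxygen in a six-membered chelate and chloride removes the ethyl group (chelation-assisted Lewis acid dealkylation of an ortho-acyl aryl ether) at a temperature that should leave the O1–C2 bond and the C2 configuration intact.

Compound list
1 | octadecanoyl chloride (stearoyl chloride) | CCCCCCCCCCCCCCCCCC(=O)Cl | starting material
2 | potassium ethyl malonate | CCOC(=O)CC(=O)[O-].[K+] | starting material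
3 | 2-(ethoxycarbonyl)-3-oxoicosanoic acid (magnesium chelate in the flask) | CCCCCCCCCCCCCCCCCC(=O)C(C(=O)O)C(=O)OCC | intermediate (not isolated)
4 | ethyl 3-oxoicosanoate | CCCCCCCCCCCCCCCCCC(=O)CC(=O)OCC | intermediate
5 | ethyl (S)-3-hydroxyicosanoate | CCCCCCCCCCCCCCCCC[C@H](O)CC(=O)OCC | intermediate
6 | (S)-icosane-1,3-diol | CCCCCCCCCCCCCCCCC[C@H](O)CCO | intermediate
7 | (S)-1-[(triisopropylsilyl)oxy]icosan-3-ol | CCCCCCCCCCCCCCCCC[C@H](O)CCO[Si](C(C)C)(C(C)C)C(C)C | intermediate
8 | trichloroethylene | ClC=C(Cl)Cl | starting material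
9 | triisopropyl{[(3S)-3-{[(E)-1,2-dichloroethenyl]oxy}icosyl]oxy}silane | CCCCCCCCCCCCCCCCC[C@H](O/C(Cl)=C\Cl)CCO[Si](C(C)C)(C(C)C)C(C)C | intermediate (not isolated)
10 | ({(3S)-1-[(triisopropylsilyl)oxy]icosan-3-yl}oxy)ethynyllithium | CCCCCCCCCCCCCCCCC[C@H](OC#C[Li])CCO[Si](C(C)C)(C(C)C)C(C)C | intermediate (not isolated)
11 | triisopropyl{[(3S)-3-(prop-1-yn-1-yloxy)icosyl]oxy}silane | CCCCCCCCCCCCCCCCC[C@H](OC#CC)CCO[Si](C(C)C)(C(C)C)C(C)C | intermediate
12 | (S)-3-(prop-1-yn-1-yloxy)icosan-1-ol | CCCCCCCCCCCCCCCCC[C@H](OC#CC)CCO | intermediate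
13 | (S)-3-(prop-1-yn-1-yloxy)icosanal | CCCCCCCCCCCCCCCCC[C@H](OC#CC)CC=O | intermediate
14 | ethoxyacetylene | CCOC#C | starting material
15 | lithium ethoxyacetylide (LiC≡COEt) | CCOC#C[Li] | intermediate (not isolated)
16 | (5S)-1-ethoxy-5-(prop-1-yn-1-yloxy)docos-1-yn-3-ol, both C3 epimers | CCCCCCCCCCCCCCCCC[C@H](OC#CC)CC(O)C#COCC | intermediate
17 | (S)-1-ethoxy-5-(prop-1-yn-1-yloxy)docos-1-yn-3-one | CCCCCCCCCCCCCCCCC[C@H](OC#CC)CC(=O)C#COCC | intermediate
18 | propyne | CC#C | starting material
19 | 1-propynyllithium (MeC≡CLi) | CC#C[Li] | intermediate (not isolated)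
20 | lithium prop-1-yn-1-olate (MeC≡COLi) | CC#C[O-].[Li+] | intermediate (not isolated)
21 | triisopropyl(prop-1-yn-1-yloxy)silane, i.e. 1-(triisopropylsilyloxy)prop-1-yne | CC#CO[Si](C(C)C)(C(C)C)C(C)C | intermediate
22 | (S)-5-ethoxy-2-heptadecyl-6,8-dimethyl-7-[(triisopropylsilyl)oxy]chroman-4-one | CCCCCCCCCCCCCCCCC[C@H]1CC(=O)c2c(OCC)c(C)c(O[Si](C(C)C)(C(C)C)C(C)C)c(C)c2O1 | intermediate
23 | (S)-5-ethoxy-2-heptadecyl-7-hydroxy-6,8-dimethylchroman-4-one | CCCCCCCCCCCCCCCCC[C@H]1CC(=O)c2c(OCC)c(C)c(O)c(C)c2O1 | intermediate
24 | (S)-2-heptadecyl-5,7-dihydroxy-6,8-dimethylchroman-4-one | CCCCCCCCCCCCCCCCC[C@H]1CC(=O)c2c(O)c(C)c(O)c(C)c2O1 | target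

Total steps: 13. Longest linear sequence: 12 (steps 1–9 and 11–13); step 10 supplies the second component of step 11.

Steps most likely to fail

Step 11. The cyclotrimerisation may be lost to self-oligomerisation of either alkyne, to insertion of the silyloxyalkyne in the reverse orientation, or to catalyst-induced decomposition of the push–pull ynone. The fallback buys the arene instead of building it and uses known reaction types only. It sets out from β-keto ester 4. Thermal condensation of 4 with purchased 2,4-dimethylbenzene-1,3,5-triol (neat, about 240 °C, ethanol and water distilled off; Mentzer-type chromone synthesis at the only free ring position) should give 2-heptadecyl-5,7-dihydroxy-6,8-dimethyl-4H-chromen-4-one F1. Silylation of both phenols (t-BuMe2SiOTf, 2,6-lutidine, CH2Cl2) should give 5,7-bis[(tert-butyldimethylsilyl)oxy]-2-heptadecyl-6,8-dimethyl-4H-chromen-4-one F2. Copper hydride asymmetric conjugate reduction of the C2=C3 bond (Cu(OAc)2, DTBM-SEGPHOS, (EtO)2MeSiH, t-BuOH, toluene; the ligand enantiomer that gives S at C2 is chosen in a trial run) should give (S)-5,7-bis[(tert-butyldimethylsilyl)oxy]-2-heptadecyl-6,8-dimethylchroman-4-one F3. Buffered fluoride as in step 12 then comes back to the route at target 24.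

Step 5. Silicon may migrate to the secondary alkoxide, the hindered alkoxide may capture dichloroacetylene sluggishly, or the elimination may stall. The fallback builds the two alkyne carbons from a formate, so that no metal alkoxide of 7 is ever formed. It sets out from alcohol 7. Formylation (acetic formic anhydride, pyridine) should give (S)-1-[(triisopropylsilyl)oxy]icosan-3-yl formate F4. Dichloromethylenation of the formyl group (PPh3, CCl4, THF, 60 °C) should give triisopropyl{[(3S)-3-[(2,2-dichloroethenyl)oxy]icosyl]oxy}silane F5. n-BuLi (2.2 equiv, −78 °C) should convert F5 into the same lithium alkoxyacetylide 10, and methylation (MeI, DMPU) comes back to the route at 11.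

Step 8. The acetylide may act as a base, deprotonating next to the aldehyde and expelling the alkynyloxy group, and the adduct may rearrange during isolation. The fallback replaces the basic lithium reagent by an organochromium nucleophile generated from a haloalkyne. It sets out from ethoxyacetylene 14 and aldehyde 13. Lithiation and iodination of 14 (n-BuLi, then I2, THF, −78 °C) should give 1-ethoxy-2-iodoethyne F6, kept as a cold solution. F6, aldehyde 13, CrCl2 and catalytic NiCl2 in THF at room temperature (Nozaki–Hiyama–Kishi alkynylation), followed by neutral aqueous work-up, come back to the route at carbinol 16.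

Further compounds
F1 | step 11 | 2-heptadecyl-5,7-dihydroxy-6,8-dimethyl-4H-chromen-4-one | CCCCCCCCCCCCCCCCCc1cc(=O)c2c(O)c(C)c(O)c(C)c2o1
F2 | step 11 | 5,7-bis[(tert-butyldimethylsilyl)oxy]-2-heptadecyl-6,8-dimethyl-4H-chromen-4-one | CCCCCCCCCCCCCCCCCc1cc(=O)c2c(O[Si](C)(C)C(C)(C)C)c(C)c(O[Si](C)(C)C(C)(C)C)c(C)c2o1
F3 | step 11 | (S)-5,7-bis[(tert-butyldimethylsilyl)oxy]-2-heptadecyl-6,8-dimethylchroman-4-one | CCCCCCCCCCCCCCCCC[C@H]1CC(=O)c2c(O[Si](C)(C)C(C)(C)C)c(C)c(O[Si](C)(C)C(C)(C)C)c(C)c2O1
F4 | step 5 | (S)-1-[(triisopropylsilyl)oxy]icosan-3-yl formate | CCCCCCCCCCCCCCCCC[C@H](OC=O)CCO[Si](C(C)C)(C(C)C)C(C)C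
F5 | step 5 | triisopropyl{[(3S)-3-[(2,2-dichloroethenyl)oxy]icosyl]oxy}silane | CCCCCCCCCCCCCCCCC[C@H](OC=C(Cl)Cl)CCO[Si](C(C)C)(C(C)C)C(C)C
F6 | step 8 | 1-ethoxy-2-iodoethyne | CCOC#CI
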